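**Plan**

- Retrosynthesis (side chain: C1' = ArOCH2, C2' = oxirane CH, C3' = oxirane C–CH3, C4' = CH2, C5' = lactone CH–O, C6' = CH2, C7' = CH–CH3, C8' = C=O): the two oxirane C–O bonds are cut first, back to the E-C2'=C3' olefin; then C5'–C6' together with the lactone O–C8' bond; then the aryl ether O–C1'; last C1'–C2' and C3'–CH3.
- Enabling feature: in the oxolan-2-one ring the carbinol carbon C5' is bonded to C6', which is β to the carbonyl C8'. The ring is therefore the adduct of an ester homoenolate and an aldehyde, and the C7' methyl centre is already present in the Roche ester.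
- Forward, chain: but-3-yn-1-ol is methylaluminated and hydroxymethylated to the E-diol; the allylic end is chlorinated and joined to 7-hydroxy-8-methoxycoumarin; the other end is oxidised to the β,γ-unsaturated aldehyde.
- Forward, rings: the zinc homoenolate from the Roche-ester iodide adds to this aldehyde and the γ-lactone (the only ring made in the route) closes in the same operation; the oxirane is made last.
- Stereochemistry: C7' (R) comes from methyl (R)-3-hydroxy-2-methylpropanoate, C5' (S) from the (1R,2R)-bis-sulfonamide titanium catalyst, C2'/C3' (R,R) from the D-fructose-derived ketone in the final epoxidation, and the E olefin from syn-carboalumination.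

Key step: step 6

Assumption: 7-hydroxy-8-methoxycoumarin is treated as a purchasable phenol, and the (1R,2R) ligand is chosen because this catalyst family delivers the alkyl group to the Si face of aldehydes, which here corresponds to 5'S.

**Step 1**
Reactants: 1 but-3-yn-1-ol
Product: 3 (E)-3-methylpent-2-ene-1,5-diol, via alkenylalane 2 (not isolated)
Conditions: Me3Al (3 equiv), Cp2ZrCl2 (0.25 equiv), CH2Cl2, 0 °C to rt; then (CH2O)n, 0 °C to rt; aq. potassium sodium tartrate
Reagents that add atoms: trimethylaluminium, C[Al](C)C; formaldehyde (as paraformaldehyde), C=O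
Why: Zirconium-catalysed methylalumination of the terminal alkyne (Negishi carboalumination) is a syn addition that puts CH3 on the internal carbon and aluminium on the terminal one, and the alkenyl–aluminium bond is hydroxymethylated by formaldehyde with retention, so the E-trisubstituted olefin should result while the free hydroxyl is carried as its aluminium alkoxide.

**Step 2**
Reactants: 3 (E)-3-methylpent-2-ene-1,5-diol
Product: 4 (E)-5-chloro-3-methylpent-3-en-1-ol
Conditions: NCS (1.3 equiv), Me2S (1.5 equiv), CH2Cl2, −25 °C to 0 °C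
Reagents that add atoms: N-chlorosuccinimide, O=C1CCC(=O)N1Cl
Why: In the Corey–Kim chlorination the sulfonium reagent from NCS and Me2S turns hydroxyls into alkoxysulfonium ions, of which only the allylic one is displaced by chloride (SN2, olefin geometry unchanged) below 0 °C, while the saturated primary alkoxysulfonium ion is hydrolysed back to the alcohol on work-up.

**Step 3**
Reactants: 4 (E)-5-chloro-3-methylpent-3-en-1-ol; 5 7-hydroxy-8-methoxy-2H-chromen-2-one
Product: 6 7-{[(E)-5-hydroxy-3-methylpent-2-en-1-yl]oxy}-8-methoxy-2H-chromen-2-one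
Conditions: K2CO3 (1.5 equiv), KI (0.1 equiv), DMF, rt to 40 °C
Reagents that add atoms: none
Why: In this Williamson ether synthesis the potassium phenoxide of 5, the only hydroxyl acidic enough for carbonate, displaces the primary allylic chloride by SN2 at C1', which should keep the E geometry and leave the aliphatic hydroxyl untouched.

**Step 4**
Reactants: 6 7-{[(E)-5-hydroxy-3-methylpent-2-en-1-yl]oxy}-8-methoxy-2H-chromen-2-one
Product: 7 (E)-5-[(8-methoxy-2-oxo-2H-chromen-7-yl)oxy]-3-methylpent-3-enal
Conditions: Dess–Martin periodinane (1.3 equiv), NaHCO3 (3 equiv), CH2Cl2, 0 °C to rt; short silica plug, used at once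
Reagents that add atoms: none
Why: Dess–Martin oxidation under hydrogencarbonate buffering converts the primary homoallylic alcohol into the aldehyde at near-neutral pH and low temperature, where the C2'=C3' bond should stay out of conjugation and the aryloxide should not be eliminated.

**Step 5**
Reactants: 8 methyl (R)-3-hydroxy-2-methylpropanoate
Product: 9 methyl (S)-3-iodo-2-methylpropanoate
Conditions: I2 (1.2 equiv), PPh3 (1.2 equiv), imidazole (1.3 equiv), CH2Cl2, 0 °C to rt
Reagents that add atoms: iodine, II
Why: In this Appel-type iodination the primary hydroxyl is activated as its oxyphosphonium ion and displaced by iodide at the CH2 carbon only, so the neighbouring stereocentre is not involved and the descriptor changes from R to S through CIP priority alone.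

**Step 6**
Reactants: 7 (E)-5-[(8-methoxy-2-oxo-2H-chromen-7-yl)oxy]-3-methylpent-3-enal; 9 methyl (S)-3-iodo-2-methylpropanoate
Product: 12 (3R,5S)-5-{(E)-4-[(8-methoxy-2-oxo-2H-chromen-7-yl)oxy]-2-methylbut-2-en-1-yl}-3-methyloxolan-2-one, via dialkylzinc 10 (not isolated), via hydroxy ester 11 (not isolated)
Conditions: 9 (3 equiv), Et2Zn (4.5 equiv, neat), CuI (0.3 mol%), 50 °C, then EtI and excess Et2Zn removed in vacuo; Ti(OiPr)4 (2 equiv), (1R,2R)-1,2-bis(trifluoromethanesulfonamido)cyclohexane (8 mol%), toluene, −20 °C; 7 (1 equiv) in toluene–CH2Cl2, −20 to 0 °C; aq. NH4Cl; then pyridinium p-toluenesulfonate (0.1 equiv), CH2Cl2, rt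
Reagents that add atoms: none
Why: Iodine–zinc exchange turns 9 into dialkylzinc 10 without touching C7'; with Ti(OiPr)4 and the bis-sulfonamide, one ester-bearing alkyl group passes from zinc to a chiral tetravalent titanium complex that also binds aldehyde 7, and C6' is delivered to the carbonyl carbon C5'. The closest known reaction type is the titanium bis-sulfonamide-catalysed enantioselective addition of ester-functionalised dialkylzincs to aldehydes, and titanium-bound ester homoenolates are established aldehyde nucleophiles. The oxolan-2-one ring closes by 5-exo-trig acyl substitution of the C5' alkoxide on the methyl ester, driven to completion by the catalytic acid if hydroxy ester 11 survives work-up. C5' (S) is set by the catalyst, which with the (1R,2R) ligand is expected to shield the Re face and deliver the alkyl group to the Si face, while C7' (R) is carried unchanged from the Roche ester, so the trans lactone rests on two independent elements. The step needs 1,2-addition to the aldehyde in preference to enolisation, to migration of the C2'=C3' double bond into conjugation and to attack on the coumarin; the weakly basic zinc and titanium alkyls, the low temperature and the inertness of the coumarin lactone and the allylic aryl ether towards organozincs should secure this.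

**Step 7**
Reactants: 12 (3R,5S)-5-{(E)-4-[(8-methoxy-2-oxo-2H-chromen-7-yl)oxy]-2-methylbut-2-en-1-yl}-3-methyloxolan-2-one
Product: 13 (3R,5S)-5-{[(2R,3R)-3-{[(8-methoxy-2-oxo-2H-chromen-7-yl)oxy]methyl}-2-methyloxiran-2-yl]methyl}-3-methyloxolan-2-one
Conditions: 1,2:4,5-di-O-isopropylidene-β-D-erythro-2,3-hexodiulo-2,6-pyranose (D-fructose-derived Shi ketone, 0.3 equiv), KHSO5 (as 2KHSO5·KHSO4·K2SO4, 1.4 equiv), K2CO3 (5.8 equiv), Bu4NHSO4 (0.05 equiv), MeCN–CH2(OMe)2–aq. Na2B4O7 buffer, pH about 10.5, 0 °C
Reagents that add atoms: potassium peroxymonosulfate, [K+].[O-]S(=O)(=O)OO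
Why: In the Shi epoxidation the chiral dioxirane formed from the ketone and KHSO5 transfers oxygen through a spiro transition state to one face of the electron-rich E-trisubstituted C2'=C3' olefin, which should give the (2'R,3'R)-oxirane under reagent control, while the electron-poor coumarin C3=C4 bond and both lactones should be left alone at 0 °C in the buffered medium.

**Compound list**

1 | but-3-yn-1-ol | C#CCCO | starting material
2 | dimethylaluminium (E)-4-(dimethylalumanyl)-3-methylbut-3-en-1-olate (alkenylalane) | C[Al](C)/C=C(\C)CCO[Al](C)C | intermediate (not isolated)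
3 | (E)-3-methylpent-2-ene-1,5-diol | OC/C=C(\C)CCO | intermediate
4 | (E)-5-chloro-3-methylpent-3-en-1-ol | ClC/C=C(\C)CCO | intermediate
5 | 7-hydroxy-8-methoxy-2H-chromen-2-one | COc1c(O)ccc2ccc(=O)oc12 | starting material
6 | 7-{[(E)-5-hydroxy-3-methylpent-2-en-1-yl]oxy}-8-methoxy-2H-chromen-2-one | COc1c(OC/C=C(\C)CCO)ccc2ccc(=O)oc12 | intermediate
7 | (E)-5-[(8-methoxy-2-oxo-2H-chromen-7-yl)oxy]-3-methylpent-3-enal | COc1c(OC/C=C(\C)CC=O)ccc2ccc(=O)oc12 | intermediate
8 | methyl (R)-3-hydroxy-2-methylpropanoate | OC[C@@H](C)C(=O)OC | starting material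
9 | methyl (S)-3-iodo-2-methylpropanoate | IC[C@@H](C)C(=O)OC | intermediate
10 | bis[(S)-3-methoxy-2-methyl-3-oxopropyl]zinc (dialkylzinc) | [Zn](C[C@@H](C)C(=O)OC)C[C@@H](C)C(=O)OC | intermediate (not isolated)
11 | methyl (2R,4S,6E)-4-hydroxy-8-[(8-methoxy-2-oxo-2H-chromen-7-yl)oxy]-2,6-dimethyloct-6-enoate (hydroxy ester, present as its metal alkoxide) | COc1c(OC/C=C(\C)C[C@@H](O)C[C@@H](C)C(=O)OC)ccc2ccc(=O)oc12 | intermediate (not isolated)
12 | (3R,5S)-5-{(E)-4-[(8-methoxy-2-oxo-2H-chromen-7-yl)oxy]-2-methylbut-2-en-1-yl}-3-methyloxolan-2-one | COc1c(OC/C=C(\C)C[C@@H]2C[C@@H](C)C(=O)O2)ccc2ccc(=O)oc12 | intermediate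
13 | (3R,5S)-5-{[(2R,3R)-3-{[(8-methoxy-2-oxo-2H-chromen-7-yl)oxy]methyl}-2-methyloxiran-2-yl]methyl}-3-methyloxolan-2-one | COc1c(OC[C@H]2O[C@]2(C)C[C@@H]2C[C@@H](C)C(=O)O2)ccc2ccc(=O)oc12 | target

**Summary**

Total step count: 7. Longest linear sequence: 6 steps (1 → 3 → 4 → 6 → 7 → 12 → 13; step 5 feeds in the second fragment).

**Steps most likely to fail**

Step 6. The ester carbonyl coordinates the zinc centre internally, so transfer of the alkyl group to titanium may be slow; the β,γ-unsaturated aldehyde then has time to enolise and move its double bond into conjugation, or conversion stays low. The fallback sets out from iodide 9 and aldehyde 7 and returns at lactone 12. Compound 9 is reduced with iBu2AlH (CH2Cl2, −78 °C) to (S)-3-iodo-2-methylpropan-1-ol F1, which is silylated (TBSCl, imidazole) to (S)-tert-butyl(3-iodo-2-methylpropoxy)dimethylsilane F2. Iodine–zinc exchange (Et2Zn, catalytic CuI) gives the non-chelating bis[(S)-3-{[tert-butyl(dimethyl)silyl]oxy}-2-methylpropyl]zinc F3. This is added to 7 under the same Ti(OiPr)4/(1R,2R)-bis-sulfonamide catalysis to give 7-{[(2E,5S,7R)-8-{[tert-butyl(dimethyl)silyl]oxy}-5-hydroxy-3,7-dimethyloct-2-en-1-yl]oxy}-8-methoxy-2H-chromen-2-one F4. HF·pyridine frees 7-{[(2E,5S,7R)-5,8-dihydroxy-3,7-dimethyloct-2-en-1-yl]oxy}-8-methoxy-2H-chromen-2-one F5. Oxidation with 2,2,6,6-tetramethylpiperidin-1-oxyl and PhI(OAc)2 takes the primary hydroxyl through the lactol to 12, so the ring is closed oxidatively instead of by acyl substitution.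

Step 7. Oxygen transfer to the inductively deactivated allylic-ether olefin may be slow or poorly face-selective, and the lactones may open at the pH the ketone needs. The fallback sets out from chloro alcohol 4 and returns at target 13; it takes the oxirane from a Sharpless asymmetric epoxidation and attaches the coumarin last. Compound 4 is etherified with 4-methoxyphenol (K2CO3, DMF) to (E)-5-(4-methoxyphenoxy)-3-methylpent-3-en-1-ol F6 and oxidised (Dess–Martin periodinane) to (E)-5-(4-methoxyphenoxy)-3-methylpent-3-enal F7. Reaction with dialkylzinc 10 as in step 6 gives, through methyl (2R,4S,6E)-4-hydroxy-8-(4-methoxyphenoxy)-2,6-dimethyloct-6-enoate F8, the lactone (3R,5S)-5-[(E)-4-(4-methoxyphenoxy)-2-methylbut-2-en-1-yl]-3-methyloxolan-2-one F9. (NH4)2Ce(NO3)6 in MeCN–H2O at 0 °C removes the aryl group to give (3R,5S)-5-[(E)-4-hydroxy-2-methylbut-2-en-1-yl]-3-methyloxolan-2-one F10. Epoxidation with Ti(OiPr)4, D-(−)-diisopropyl tartrate and t-BuOOH (4 Å sieves, CH2Cl2, −20 °C) should give (3R,5S)-5-{[(2R,3R)-3-(hydroxymethyl)-2-methyloxiran-2-yl]methyl}-3-methyloxolan-2-one F11. Mitsunobu etherification of F11 with phenol 5 (PPh3, diisopropyl azodicarboxylate, THF) gives 13.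

Step 2. Chemoselectivity between the allylic and the saturated primary hydroxyl may be incomplete, with double activation, chlorination at the wrong end or methylthiomethyl ether formation. The fallback sets out from 1 and returns at alcohol 6; it separates the two hydroxyls by a protecting group before the olefin is built and makes the aryl ether by Mitsunobu reaction. Compound 1 is silylated (TBSCl, imidazole) to tert-butyl(but-3-yn-1-yloxy)dimethylsilane F12. Carboalumination as in step 1 gives [(E)-4-{[tert-butyl(dimethyl)silyl]oxy}-2-methylbut-1-en-1-yl]dimethylalumane F13, which paraformaldehyde converts into (E)-5-{[tert-butyl(dimethyl)silyl]oxy}-3-methylpent-2-en-1-ol F14. Mitsunobu etherification with 5 (PPh3, diisopropyl azodicarboxylate, THF) gives 7-{[(E)-5-{[tert-butyl(dimethyl)silyl]oxy}-3-methylpent-2-en-1-yl]oxy}-8-methoxy-2H-chromen-2-one F15, and HF·pyridine in THF returns 6.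

**Further compounds**

F1 | step 6 | (S)-3-iodo-2-methylpropan-1-ol | IC[C@@H](C)CO
F2 | step 6 | (S)-tert-butyl(3-iodo-2-methylpropoxy)dimethylsilane | IC[C@@H](C)CO[Si](C)(C)C(C)(C)C
F3 | step 6 | bis[(S)-3-{[tert-butyl(dimethyl)silyl]oxy}-2-methylpropyl]zinc | [Zn](C[C@@H](C)CO[Si](C)(C)C(C)(C)C)C[C@@H](C)CO[Si](C)(C)C(C)(C)C
F4 | step 6 | 7-{[(2E,5S,7R)-8-{[tert-butyl(dimethyl)silyl]oxy}-5-hydroxy-3,7-dimethyloct-2-en-1-yl]oxy}-8-methoxy-2H-chromen-2-one | COc1c(OC/C=C(\C)C[C@@H](O)C[C@@H](C)CO[Si](C)(C)C(C)(C)C)ccc2ccc(=O)oc12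
F5 | step 6 | 7-{[(2E,5S,7R)-5,8-dihydroxy-3,7-dimethyloct-2-en-1-yl]oxy}-8-methoxy-2H-chromen-2-one | COc1c(OC/C=C(\C)C[C@@H](O)C[C@@H](C)CO)ccc2ccc(=O)oc12
F6 | step 7 | (E)-5-(4-methoxyphenoxy)-3-methylpent-3-en-1-ol | COc1ccc(OC/C=C(\C)CCO)cc1
F7 | step 7 | (E)-5-(4-methoxyphenoxy)-3-methylpent-3-enal | COc1ccc(OC/C=C(\C)CC=O)cc1
F8 | step 7 | methyl (2R,4S,6E)-4-hydroxy-8-(4-methoxyphenoxy)-2,6-dimethyloct-6-enoate | COc1ccc(OC/C=C(\C)C[C@@H](O)C[C@@H](C)C(=O)OC)cc1
F9 | step 7 | (3R,5S)-5-[(E)-4-(4-methoxyphenoxy)-2-methylbut-2-en-1-yl]-3-methyloxolan-2-one | COc1ccc(OC/C=C(\C)C[C@@H]2C[C@@H](C)C(=O)O2)cc1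
F10 | step 7 | (3R,5S)-5-[(E)-4-hydroxy-2-methylbut-2-en-1-yl]-3-methyloxolan-2-one | OC/C=C(\C)C[C@@H]1C[C@@H](C)C(=O)O1
F11 | step 7 | (3R,5S)-5-{[(2R,3R)-3-(hydroxymethyl)-2-methyloxiran-2-yl]methyl}-3-methyloxolan-2-one | OC[C@H]1O[C@]1(C)C[C@@H]1C[C@@H](C)C(=O)O1
F12 | step 2 | tert-butyl(but-3-yn-1-yloxy)dimethylsilane | C#CCCO[Si](C)(C)C(C)(C)C
F13 | step 2 | [(E)-4-{[tert-butyl(dimethyl)silyl]oxy}-2-methylbut-1-en-1-yl]dimethylalumane | C[Al](C)/C=C(\C)CCO[Si](C)(C)C(C)(C)C
F14 | step 2 | (E)-5-{[tert-butyl(dimethyl)silyl]oxy}-3-methylpent-2-en-1-ol | OC/C=C(\C)CCO[Si](C)(C)C(C)(C)C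
F15 | step 2 | 7-{[(E)-5-{[tert-butyl(dimethyl)silyl]oxy}-3-methylpent-2-en-1-yl]oxy}-8-methoxy-2H-chromen-2-one | COc1c(OC/C=C(\C)CCO[Si](C)(C)C(C)(C)C)ccc2ccc(=O)oc12
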